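**Retrosynthetic overview**
- The target is opened at the angelate ester to a 4α-acetoxy-3α-hydroxy cis-eudesman-8-one.
- The decalin (C5–C10 bond and C4–O bond) comes from a proton-initiated transannular closure of a (3R)-3-acetoxy-(1(10)E,4Z)-germacra-1(10),4-dien-8-one. The C3 acetate captures C4 and is relayed to O4 through a cyclic orthoester.
- The ten-membered ring (C6–C7, the farnesane C1–C10 bond) comes from allylation of a regiodefined enolate by a (2Z)-allylic chloride, an imitation of diphosphate ionisation and 1,10-closure.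
- The acyclic (2Z,6E)-farnesane comes from an asymmetric Nozaki–Hiyama–Kishi union of (Z)-3-iodobut-2-en-1-ol with a C11 keto aldehyde built from prenal, propargyl bromide, AlMe3 and ethylene oxide.
- Ring order: ten-membered ring first, then both six-membered rings in one transannular step.

Assumption: the SMILES is taken as written, a cis-fused eudesmane (3R,4S,5S,7R,10R: 3α-angelate, 4α-acetoxy/4β-methyl, 5β-H, 7β-isopropyl, 10β-methyl); ring compounds carry germacrane/eudesmane numbering, acyclic ones farnesane numbering; in step 5 the ligand antipode that gives the 4R carbinol is used.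

**Step 1**
Reactants: 1 3-methylbut-2-enal; 2 3-bromoprop-1-yne
Product: 3 6-methylhept-5-en-1-yn-4-ol (racemic)
Conditions: Zn dust, THF/sat. aq NH4Cl, 0 °C to rt
Reagents that add atoms: none
Why: Barbier-type zinc propargylation adds 1,2 to the enal; the racemic carbinol centre is oxidised away in step 3.

**Step 2**
Reactants: 3 6-methylhept-5-en-1-yn-4-ol
Product: 5 (3E)-4,8-dimethylnona-3,7-diene-1,6-diol (racemic), via alkenylalane 4 (not isolated)
Conditions: AlMe3 (3 equiv), Cp2ZrCl2 (0.25 equiv), CH2Cl2, 0 °C to rt; evaporate; n-BuLi, THF, −30 °C; ethylene oxide, −30 °C to rt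
Reagents that add atoms: trimethylaluminium, C[Al](C)C; ethylene oxide, C1CO1
Why: Negishi zirconium-catalysed syn-carboalumination puts methyl on the internal and aluminium on the terminal alkyne carbon (this sets the E-trisubstituted alkene), and the derived alanate opens ethylene oxide with retention at the alkenyl carbon.

**Step 3**
Reactants: 5 (3E)-4,8-dimethylnona-3,7-diene-1,6-diol
Product: 6 (3E)-4,8-dimethyl-6-oxonona-3,7-dienal
Conditions: Dess–Martin periodinane (2.4 equiv), NaHCO3, CH2Cl2, 0 °C; used crude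
Reagents that add atoms: none
Why: Buffered Dess–Martin oxidation converts both carbinols without enolisation, so the skipped enone and the β,γ-unsaturated aldehyde are obtained without alkene migration.

**Step 4**
Reactants: 7 but-2-yn-1-ol
Product: 9 (2Z)-3-iodobut-2-en-1-ol, via alkenylaluminate 8 (not isolated)
Conditions: NaAlH2(OCH2CH2OCH3)2, THF, 0 °C to rt; then I2, −78 to 0 °C
Reagents that add atoms: iodine, [I][I]
Why: Hydroxyl-directed trans-hydroalumination places aluminium on C3 cis to the carbinol carbon, and iodinolysis with retention gives the Z-iodide as a single isomer.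

**Step 5**
Reactants: 6 (3E)-4,8-dimethyl-6-oxonona-3,7-dienal; 9 (2Z)-3-iodobut-2-en-1-ol
Product: 10 (2Z,4R,6E)-1,4-dihydroxy-3,7,11-trimethyldodeca-2,6,10-trien-9-one
Conditions: CrCl2 (10 mol%), chiral oxazoline–sulfonamide ligand (11 mol%), 1,8-bis(dimethylamino)naphthalene, NiCl2 (2 mol%), Mn, Cp2ZrCl2, LiCl, MeCN, rt
Reagents that add atoms: none
Why: Catalytic asymmetric Nozaki–Hiyama–Kishi alkenylation is aldehyde-selective (the enone is untouched), keeps the Z-alkene, tolerates the free hydroxyl and sets the 4R carbinol (future C3) by ligand control at chromium.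

**Step 6**
Reactants: 10 (2Z,4R,6E)-1,4-dihydroxy-3,7,11-trimethyldodeca-2,6,10-trien-9-one
Product: 13 (2Z,4R,6E)-1-chloro-3,7,11-trimethyl-9-oxododeca-2,6,10-trien-4-yl acetate, via allylic mesylate 11 (not isolated), via chloro alcohol 12 (not isolated)
Conditions: MsCl, 2,4,6-collidine, LiCl, DMF, 0 °C; then Ac2O, DMAP (5 mol%), 0 °C to rt
Reagents that add atoms: lithium chloride, [Li+].[Cl-]; acetic anhydride, CC(=O)OC(C)=O
Why: Under Meyers–Collington conditions the primary allylic alcohol is mesylated first and displaced by chloride without allylic shift, and the remaining secondary alcohol is then acetylated in the same flask; no stereocentre is touched.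

**Step 7**
Reactants: 13 (2Z,4R,6E)-1-chloro-3,7,11-trimethyl-9-oxododeca-2,6,10-trien-4-yl acetate
Product: 15 (3R)-3-acetoxy-(1(10)E,4Z)-germacra-1(10),4-dien-8-one as a C7 epimer mixture, via silyl enol ether 14 (not isolated)
Conditions: [(Ph3P)CuH]6 (3 mol%), PhMe2SiH, toluene, 0 °C; then slow addition to Bu4N[Ph3SiF2], Bu4NI (cat.), THF (2 mM), 45 °C
Reagents that add atoms: none
Why: Proposed new method: copper hydride adds 1,4 to the β,β-disubstituted enone and the silane fixes the enolate regiospecifically on farnesane C10, then fluoride releases this one enolate, which displaces the primary (Z)-allylic chloride by SN2 under high dilution to close the ten-membered ring between farnesane C1 and C10; the closest known chemistry is CuH/silane conjugate hydrosilylation, Kuwajima–Noyori fluoride-mediated alkylation of silyl enol ethers and germacrane ring closure by intramolecular allylation of stabilised carbanions; the new C7 centre is uncontrolled here and corrected in step 8.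

**Step 8**
Reactants: 15 (3R)-3-acetoxy-(1(10)E,4Z)-germacra-1(10),4-dien-8-one
Product: 18 (3R,4S,5S,7R,10R)-4-acetoxy-3-hydroxyeudesman-8-one, via acetoxonium ion 16 (not isolated), via cyclic orthoester 17 (not isolated)
Conditions: Tf2NH (1.1 equiv), CH2Cl2, −78 to −40 °C; then NaOMe, MeOH, −40 °C to rt; then 80% aq AcOH, 0 °C
Reagents that add atoms: water, O
Why: Proposed new method: protonation of the 1(10)E alkene at C1 triggers chair-like attack of C5 on C10 while the pseudo-axial C3 acetate carbonyl closes on C4 anti to the new bond, so the 4Z geometry puts the C4 methyl cis to H5, the 1(10)E geometry puts the C10 methyl cis to H5 and the cis-fused dioxolanylium puts O4 cis to O3 (3R gives 4S,5S,10R); methoxide turns the ion into the base-stable orthoester, under which C7 equilibrates to the equatorial 7β-isopropyl epimer, and mild aqueous acid then opens the orthoester to the axial tertiary acetate and equatorial alcohol (King–Allbutt selectivity); the closest known chemistry is the acid-induced germacrene-to-eudesmane cyclisation and anchimeric acetoxy participation.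

**Step 9**
Reactants: 18 (3R,4S,5S,7R,10R)-4-acetoxy-3-hydroxyeudesman-8-one; 19 angelic acid
Product: 21 (3R,4S,5S,7R,10R)-4-acetoxy-8-oxoeudesman-3-yl (2Z)-2-methylbut-2-enoate, via mixed anhydride 20 (not isolated)
Conditions: 19, 2,4,6-Cl3C6H2COCl, Et3N, toluene, rt; filter; then 18, 80 °C
Reagents that add atoms: none
Why: Thermal acylation of the equatorial secondary alcohol by the Yamaguchi-type mixed anhydride without nucleophilic catalyst transfers the angeloyl group with no Z-to-E isomerisation and leaves the tertiary acetate and all stereocentres untouched.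

**Compound list**
1 | 3-methylbut-2-enal | CC(C)=CC=O | starting material
2 | 3-bromoprop-1-yne | C#CCBr | starting material
3 | 6-methylhept-5-en-1-yn-4-ol (racemic) | C#CCC(O)C=C(C)C | intermediate
4 | (E)-alkenyl(dimethyl)alane with dimethylaluminium alkoxide | C[Al](C)/C=C(\C)CC(O[Al](C)C)C=C(C)C | intermediate
5 | (3E)-4,8-dimethylnona-3,7-diene-1,6-diol (racemic) | OCC/C=C(\C)CC(O)C=C(C)C | intermediate
6 | (3E)-4,8-dimethyl-6-oxonona-3,7-dienal | O=CC/C=C(\C)CC(=O)C=C(C)C | intermediate
7 | but-2-yn-1-ol | CC#CCO | starting material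
8 | sodium cyclic (Z)-alkenylaluminate (3-methyl-2,5-dihydro-1,2-oxaaluminole with two 2-methoxyethoxy groups on Al) | CC1=CCO[Al-]1(OCCOC)OCCOC.[Na+] | intermediate
9 | (2Z)-3-iodobut-2-en-1-ol | C/C(I)=C/CO | intermediate
10 | (2Z,4R,6E)-1,4-dihydroxy-3,7,11-trimethyldodeca-2,6,10-trien-9-one | OC/C=C(/C)[C@H](O)C/C=C(\C)CC(=O)C=C(C)C | intermediate
11 | (2Z,4R,6E)-4-hydroxy-3,7,11-trimethyl-9-oxododeca-2,6,10-trien-1-yl methanesulfonate | CS(=O)(=O)OC/C=C(/C)[C@H](O)C/C=C(\C)CC(=O)C=C(C)C | intermediate
12 | (2Z,4R,6E)-1-chloro-4-hydroxy-3,7,11-trimethyldodeca-2,6,10-trien-9-one | ClC/C=C(/C)[C@H](O)C/C=C(\C)CC(=O)C=C(C)C | intermediate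
13 | (2Z,4R,6E)-1-chloro-3,7,11-trimethyl-9-oxododeca-2,6,10-trien-4-yl acetate | ClC/C=C(/C)[C@H](OC(C)=O)C/C=C(\C)CC(=O)C=C(C)C | intermediate
14 | (2Z,4R,6E,9Z)-1-chloro-9-[dimethyl(phenyl)silyloxy]-3,7,11-trimethyldodeca-2,6,9-trien-4-yl acetate | ClC/C=C(/C)[C@H](OC(C)=O)C/C=C(\C)C/C(O[Si](C)(C)c1ccccc1)=C/C(C)C | intermediate
15 | (3R)-3-acetoxy-(1(10)E,4Z)-germacra-1(10),4-dien-8-one, C7 epimer mixture | O=C1C/C(C)=C/C[C@@H](OC(C)=O)/C(C)=C\CC1C(C)C | intermediate
16 | 3α,4α-fused 2-methyl-1,3-dioxolan-2-ylium ion of 5βH-eudesman-8-one (C7 mixture, triflimide salt) | C[C+]3O[C@@H]1CC[C@]2(C)CC(=O)C(C(C)C)C[C@@H]2[C@]1(C)O3 | intermediate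
17 | 3α,4α-O-(1-methoxyethylidene)-5βH-eudesman-8-one, 7β-isopropyl (cyclic methyl orthoacetate) | COC3(C)O[C@@H]1CC[C@]2(C)CC(=O)[C@@H](C(C)C)C[C@@H]2[C@]1(C)O3 | intermediate
18 | (3R,4S,5S,7R,10R)-4-acetoxy-3-hydroxyeudesman-8-one | O[C@@H]1CC[C@]2(C)CC(=O)[C@@H](C(C)C)C[C@@H]2[C@]1(C)OC(C)=O | intermediate
19 | angelic acid, (2Z)-2-methylbut-2-enoic acid | C/C=C(/C)C(=O)O | starting material
20 | angelic 2,4,6-trichlorobenzoic anhydride | C/C=C(/C)C(=O)OC(=O)c1c(Cl)cc(Cl)cc1Cl | intermediate
21 | (3R,4S,5S,7R,10R)-4-acetoxy-8-oxoeudesman-3-yl (2Z)-2-methylbut-2-enoate (CNP0322180.1) | C/C=C(/C)C(=O)O[C@@H]1CC[C@]2(C)CC(=O)[C@@H](C(C)C)C[C@@H]2[C@]1(C)OC(C)=O | target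

**Step count**
Total steps: 9. Longest linear sequence: 8 (steps 1, 2, 3, 5, 6, 7, 8, 9).

**Steps most likely to fail, with fallbacks**

Step 5. The aldehyde 6 is fragile (β,γ-unsaturated, next to a skipped enone) and the enantioselectivity with this Z-trisubstituted iodide is unproven. The fallback sets out from 9 and 6 and returns at 10. Iodide 9 is silylated (TBSCl, imidazole) to the tert-butyldimethylsilyl ether F1. Halogen–metal exchange (t-BuLi, then ZnBr2) converts it into the alkenylzinc bromide F2. F2 is added to 6 under amino-alcohol control (3-exo-morpholinoisoborneol, antipode chosen for 4R) to give the mono-silylated diol F3. HF·pyridine then releases 10.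

Step 7. The fluoride-generated enolate may transfer a proton to the more acidic C9 methylene before ring closure, or oligomerise. Copper hydride may also reduce the allylic chloride. The fallback sets out from 10 and returns at 15. ClCO2Me/pyridine at −40 °C acylates the primary hydroxyl and Ac2O the secondary one, giving the methyl carbonate acetate F4. The same CuH/PhMe2SiH reduction gives the silyl enol ether F5. Pd(PPh3)4 in dilute THF then ionises the primary allylic carbonate; the liberated methoxide desilylates the enol ether and the ion-paired enolate attacks the unsubstituted allyl terminus (Tsuji allylation of silyl enol ethers by allyl carbonates). The weakness is partial Z-to-E erosion in the allylpalladium intermediate.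

Step 8. Three things can go wrong: a competing ring conformer may cyclise without acetate participation and give the diastereomeric series; the 1(10) alkene may slip into conjugation with the ketone; or the orthoester may open to the wrong hydroxy acetate. The fallback sets out from 12 (isolated by leaving out the acetylation of step 6) and returns at 21.
- Boc2O/DMAP gives the tert-butyl carbonate F6.
- The step 7 conditions give silyl enol ether F7 and then the ten-membered carbonate F8.
- Tf2NH triggers the same transannular closure, but the more nucleophilic carbonate carbonyl captures C4 and loses 2-methylpropene, giving the neutral cis-3,4-cyclic carbonate F9.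
- K2CO3/MeOH cleaves the carbonate and equilibrates C7, giving the cis-diol F10.
- Mixed anhydride 20 acylates only the secondary hydroxyl, giving the hydroxy angelate F11.
- Ac2O with catalytic TMSOTf at −20 °C acetylates the tertiary hydroxyl to 21.

**Further compounds**
F1 | step 5 | tert-butyl{[(2Z)-3-iodobut-2-en-1-yl]oxy}dimethylsilane | C/C(I)=C/CO[Si](C)(C)C(C)(C)C
F2 | step 5 | (Z)-alkenylzinc bromide from F1 | C/C([Zn]Br)=C/CO[Si](C)(C)C(C)(C)C
F3 | step 5 | (2Z,4R,6E)-1-(tert-butyldimethylsilyloxy)-4-hydroxy-3,7,11-trimethyldodeca-2,6,10-trien-9-one | CC(C)(C)[Si](C)(C)OC/C=C(/C)[C@H](O)C/C=C(\C)CC(=O)C=C(C)C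
F4 | step 7 | (2Z,4R,6E)-1-(methoxycarbonyloxy)-3,7,11-trimethyl-9-oxododeca-2,6,10-trien-4-yl acetate | COC(=O)OC/C=C(/C)[C@H](OC(C)=O)C/C=C(\C)CC(=O)C=C(C)C
F5 | step 7 | dimethyl(phenyl)silyl enol ether of F4 | COC(=O)OC/C=C(/C)[C@H](OC(C)=O)C/C=C(\C)C/C(O[Si](C)(C)c1ccccc1)=C/C(C)C
F6 | step 8 | tert-butyl (2Z,4R,6E)-1-chloro-3,7,11-trimethyl-9-oxododeca-2,6,10-trien-4-yl carbonate | ClC/C=C(/C)[C@H](OC(=O)OC(C)(C)C)C/C=C(\C)CC(=O)C=C(C)C
F7 | step 8 | dimethyl(phenyl)silyl enol ether of F6 | ClC/C=C(/C)[C@H](OC(=O)OC(C)(C)C)C/C=C(\C)C/C(O[Si](C)(C)c1ccccc1)=C/C(C)C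
F8 | step 8 | (3R)-3-(tert-butoxycarbonyloxy)-(1(10)E,4Z)-germacra-1(10),4-dien-8-one, C7 mixture | O=C1C/C(C)=C/C[C@@H](OC(=O)OC(C)(C)C)/C(C)=C\CC1C(C)C
F9 | step 8 | 3α,4α-carbonyldioxy-5βH-eudesman-8-one, C7 mixture | O=C3O[C@@H]1CC[C@]2(C)CC(=O)C(C(C)C)C[C@@H]2[C@]1(C)O3
F10 | step 8 | (3R,4S,5S,7R,10R)-3,4-dihydroxyeudesman-8-one | O[C@@H]1CC[C@]2(C)CC(=O)[C@@H](C(C)C)C[C@@H]2[C@]1(C)O
F11 | step 8 | (3R,4S,5S,7R,10R)-4-hydroxy-8-oxoeudesman-3-yl (2Z)-2-methylbut-2-enoate | C/C=C(/C)C(=O)O[C@@H]1CC[C@]2(C)CC(=O)[C@@H](C(C)C)C[C@@H]2[C@]1(C)O
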